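The decalin is cut at C1–C10 and C4–C5. Ring B then carries oxygen at C6 and C9 and methyl-bearing carbons at C8 and C10, the pattern of 2,6-dimethyl-1,4-benzoquinone, and the C5–C10 fusion is cis, as a cycloaddition delivers. One catalytic enantioselective Diels–Alder reaction of this achiral quinone, whose two alkenes are equivalent, with 4-methylpenta-1,3-diene closes ring A, creates C5 and the quaternary C10 and supplies all ring B functionality. Afterwards C8 is set by hydroxyl-directed hydrogenation, a C11–C16 ethynyl hydroxy-lactone from (R)-malic acid is added to the C9 ketone, C6 is turned into the equatorial alcohol, and acid closes the C9–O bond of the spiro ether.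

Key step: step 1

Remark (assumption on the chemistry): the target SMILES is read literally as (5S,6S,8R,9R,10R,13R), a cis-fused decalin with H-5, CH3-10, 6-OAc, CH3-8 and the C9–O bond on one face of ring B, called β below (α is the opposite face; labdane numbering throughout); the side-chain building block must supply six carbons, C11–C16.

Step 1
Reactants: 1 2,6-dimethyl-1,4-benzoquinone; 2 4-methylpenta-1,3-diene
Product: 3 (4aS,8aR)-2,5,5,8a-tetramethyl-4a,5,8,8a-tetrahydronaphthalene-1,4-dione
Conditions: (S)-3,3-diphenyl-1-(o-tolyl)tetrahydro-1H,3H-pyrrolo[1,2-c][1,3,2]oxazaborole (20 mol %), Tf2NH (20 mol %), 2 (5 equiv, slow addition), CH2Cl2, −78 → −40 °C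
Reagents that add atoms: none
Why: The protonated oxazaborolidine binds the future C6 carbonyl oxygen of 1 (the only quinone oxygen flanked by C–H) syn to C5–H, and the diene adds to the activated C5=C10 bond in a concerted, strongly asynchronous [4+2] cycloaddition in which C1–C10 forms ahead of C4–C5. The closest known reaction type is the enantioselective Diels–Alder reaction of methyl-substituted 1,4-benzoquinones with 1,3-dienes under cationic oxazaborolidine catalysis, of which a diene with a gem-dimethyl terminus is a slow member. Ring A is closed as a cyclohexene by suprafacial endo cycloaddition, so the C5–C10 fusion is necessarily cis. C5 and C10 are formed together: their relative configuration follows from suprafacial addition and their absolute configuration from the catalyst, one C-phenyl group of which covers one face of the bound C5=C10 bond so that the diene enters from the face on which C6→C5→C10 runs clockwise; the (S)-catalyst is chosen with this binding model, and the (R)-catalyst would give the antipode. The step needs regioselectivity, secured by pairing the nucleophilic CH2 terminus of 2 with the methyl-bearing β-carbon C10 of the coordinated enone (the CMe2 terminus thereby avoids the quaternary centre), and periselectivity against ene reaction or cationic oligomerisation of 2, addressed by low temperature, excess diene and slow addition. Site selectivity is no issue because the two quinone alkenes are equivalent, and the quaternary C10 blocks aromatisation of 3.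

Step 2
Reactants: 3 cis-fused enedione
Product: 4 (4R,4aS,8aR)-4-hydroxy-2,5,5,8a-tetramethyl-4a,5,8,8a-tetrahydronaphthalen-1(4H)-one (6α-hydroxy enone)
Conditions: NaBH4 (1.0 equiv), CeCl3·7H2O (1.1 equiv), MeOH–CH2Cl2, −78 °C
Reagents that add atoms: none
Why: Luche reduction is 1,2-selective and attacks the less hindered C6 carbonyl (C9 is flanked by the quaternary C10 and the methyl-bearing C8) from the convex β-face, away from ring A folded under ring B, so the new C6 stereocentre carries a 6α-hydroxyl that masks C6 and directs the next step.

Step 3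
Reactants: 4 6α-hydroxy enone
Product: 5 (2R,4R,4aS,8aR)-4-hydroxy-2,5,5,8a-tetramethyloctahydronaphthalen-1(2H)-one (6α-OH; 8β-CH3; C9 ketone)
Conditions: H2 (1 atm), [Ir(cod)(PCy3)(py)]PF6 (5 mol %), CH2Cl2, 0 °C → rt
Reagents that add atoms: none
Why: In this hydroxyl-directed homogeneous hydrogenation the cationic iridium catalyst binds the allylic 6α-hydroxyl and delivers H2 to the α-face of C7=C8, so C8 receives hydrogen cis to the hydroxyl and CH3-8 becomes β (undirected β-face hydrogenation would give the 8-epimer), while C2=C3 is saturated in the same operation and the neutral medium leaves the epimerisable C8 untouched.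

Step 4
Reactants: 6 (R)-malic acid
Product: 7 2-[(2R,4R)-2-tert-butyl-5-oxo-1,3-dioxolan-4-yl]acetic acid
Conditions: pivalaldehyde (1.5 equiv), TsOH·H2O (cat.), H2SO4 (cat.), pentane, reflux with water separator; recrystallisation
Reagents that add atoms: pivalaldehyde, CC(C)(C)C=O
Why: Acid-catalysed acetalisation of the α-hydroxy acid unit gives the 2-tert-butyl-1,3-dioxolan-4-one, whose cis isomer is favoured and purified by crystallisation, and the new acetal centre stores the chirality of the carbon that becomes C13.

Step 5
Reactants: 7 dioxolanone acid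
Product: 9 2-[(2R,4S)-2-tert-butyl-4-(hydroxymethyl)-5-oxo-1,3-dioxolan-4-yl]acetic acid, via dilithium enolate 8 (not isolated)
Conditions: LiN(SiMe3)2 (2.2 equiv), THF, −78 °C; CH2O (gas from cracked paraformaldehyde), −78 → −40 °C; aq. NH4Cl
Reagents that add atoms: formaldehyde, C=O
Why: In this aldol hydroxymethylation with self-regeneration of the stereocentre, double deprotonation gives the carboxylate ester-enolate 8, whose planar C13 is attacked by formaldehyde on the face opposite the acetal tert-butyl group, so the quaternary C13 forms with retention of the original sense and C12 enters as CH2OH.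

Step 6
Reactants: 9 hydroxymethyl dioxolanone acid
Product: 11 (3S)-3-hydroxy-3-(hydroxymethyl)oxolan-2-one, via diol 10 (not isolated)
Conditions: BH3·SMe2 (3 equiv), THF, 0 °C → rt; MeOH; then TsOH·H2O (10 mol %), CH2Cl2, rt
Reagents that add atoms: none
Why: Borane reduces the free carboxylic acid chemoselectively without touching the dioxolanone, and acid then drives transesterification of the new C15 hydroxyl onto the dioxolanone carbonyl (γ-lactone strongly preferred over a β-lactone from the hydroxymethyl group) with loss of pivalaldehyde, C13 being untouched.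

Step 7
Reactants: 11 diol lactone
Product: 12 (3S)-3-(triethylsilyloxy)-3-[(triethylsilyloxy)methyl]oxolan-2-one
Conditions: Et3SiOTf (2.5 equiv), 2,6-lutidine (4 equiv), CH2Cl2, −78 → 0 °C
Reagents that add atoms: triethylsilyl triflate, CC[Si](CC)(CC)OS(=O)(=O)C(F)(F)F
Why: Silylation with the silyl triflate and 2,6-lutidine is forceful enough to cap the hindered tertiary C13 hydroxyl as well as the primary one, which protects C13–O through oxidation, homologation and the organometallic step.

Step 8
Reactants: 12 bis-silyl ether
Product: 13 (3S)-2-oxo-3-(triethylsilyloxy)oxolane-3-carbaldehyde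
Conditions: (COCl)2 (4 equiv), DMSO (8 equiv), CH2Cl2, −78 → −35 °C; Et3N, −78 °C → rt
Reagents that add atoms: none
Why: Under Swern oxidation conditions the chlorodimethylsulfonium reagent cleaves and oxidises the unhindered primary triethylsilyl ether directly to the aldehyde while the tertiary silyl ether and the lactone survive, and the aldehyde cannot epimerise because C13 bears no hydrogen.

Step 9
Reactants: 13 aldehyde
Product: 14 (3S)-3-ethynyl-3-(triethylsilyloxy)oxolan-2-one
Conditions: Me3SiCHN2 (1.3 equiv), LiN(iPr)2 (1.3 equiv), THF, −78 °C; then 13, −78 → 0 °C; aq. NH4Cl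
Reagents that add atoms: (trimethylsilyl)diazomethane, C[Si](C)(C)C=[N+]=[N-]
Why: In this Colvin rearrangement lithiated trimethylsilyldiazomethane adds to the aldehyde (far more electrophilic than the α,α-disubstituted lactone at −78 °C), and Peterson-type elimination, loss of N2 and 1,2-hydrogen shift of the alkylidene carbene give the terminal alkyne whose new carbon is C11, so 14 is the complete C11–C16 fragment.

Step 10
Reactants: 14 ethynyl lactone; 5 hydroxy ketone
Product: 16 propargylic alcohol (6α-OH; 8β-CH3; 9α-OH; 9β-C≡C bonded to C13 of the silyloxy lactone), via dichlorocerium acetylide 15 (not isolated)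
Conditions: 14 (2.5 equiv), LiN(iPr)2 (2.5 equiv), THF, −78 °C; CeCl3 (anhydrous, 2.6 equiv), −78 °C; then 5, −78 → −30 °C; aq. NH4Cl
Reagents that add atoms: none
Why: In this 1,2-addition of an organocerium acetylide to a hindered, enolisable ketone the weakly basic acetylide 15 (trivalent cerium) should add to the C9 carbonyl faster than it deprotonates C8–H or attacks the neopentylic lactone of another molecule, the excess being consumed by the free 6α-hydroxyl, and axial β-face attack is expected to give the 9α-carbinol, although the C9 configuration is irrelevant because C9 is ionised in step 15.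

Step 11
Reactants: 16 propargylic alcohol
Product: 17 saturated diol (6α-OH; 9α-OH; 13-OSiEt3; C11 and C12 now CH2)
Conditions: H2 (1 atm), Pd/C (10 wt %), EtOAc, rt
Reagents that add atoms: none
Why: Heterogeneous hydrogenation saturates the C11≡C12 triple bond to the two ring C methylenes without creating a stereocentre, and the lactone, silyl ether and hindered tertiary alcohol should survive under these neutral conditions.

Step 12
Reactants: 17 saturated diol
Product: 18 6-oxo compound (C6 ketone; 9α-OH; 13-OSiEt3)
Conditions: Dess–Martin periodinane (1.3 equiv), NaHCO3, CH2Cl2, 0 °C → rt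
Reagents that add atoms: none
Why: Dess–Martin oxidation of the only secondary alcohol under buffered, non-enolising conditions returns the C6 ketone without epimerising C5, the tertiary C9 hydroxyl and the silyl ether being inert.

Step 13
Reactants: 18 6-oxo compound
Product: 19 6β-alcohol (equatorial)
Conditions: SmI2 (2.5 equiv), H2O (50 equiv), THF, 0 °C
Reagents that add atoms: none
Why: In this single-electron ketone reduction with SmI2–H2O (divalent samarium) the ketyl and organosamarium intermediates are protonated to the thermodynamically preferred equatorial 6β-alcohol (ring B is a chair fixed by the quaternary C9 and the equatorial CH3-8, and the axial α-position is 1,3-diaxial to C1), whereas hydride reagents would again attack from the β-face and return the 6α-epimer, and five-membered lactones are inert to this reagent.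

Step 14
Reactants: 19 6β-alcohol
Product: 20 6β-acetate
Conditions: Ac2O (3 equiv), pyridine, DMAP (10 mol %), CH2Cl2, rt
Reagents that add atoms: acetic anhydride, CC(=O)OC(C)=O
Why: Standard acylation esterifies the secondary 6β-hydroxyl, while the neopentylic tertiary C9 hydroxyl is too hindered to react.

Step 15
Reactants: 20 6β-acetate
Product: 21 target CNP0081177.1: (5S,6S,8R,9R,10R,13R)-6-acetoxy-9,13-epoxylabdan-16,15-olide
Conditions: TsOH·H2O (20 mol %), CH2Cl2, 0 °C → rt
Reagents that add atoms: none
Why: In this acid-catalysed cyclodehydration of a 1,4-diol derivative (SN1 etherification) only the tertiary C9–O bond ionises (a cation at C13 would sit α to the lactone carbonyl), and the C13 oxygen, as silyl ether or as the alcohol released in situ, closes the tetrahydrofuran by 5-exo attack on the β-face of the C9 cation (axial approach, the α-face being blocked by the axial C1 methylene), which places the ether oxygen β and C11 α as in the target while C8, C13 and the acetate are unaffected.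

Compound list
1 | 2,6-dimethyl-1,4-benzoquinone | CC1=CC(=O)C=C(C)C1=O | starting material
2 | 4-methylpenta-1,3-diene | CC(C)=CC=C | starting material
3 | (4aS,8aR)-2,5,5,8a-tetramethyl-4a,5,8,8a-tetrahydronaphthalene-1,4-dione (cis-fused; C6 and C9 carbonyls, C7=C8, C2=C3) | O=C1C=C(C)C(=O)[C@]2(C)CC=CC(C)(C)[C@H]12 | intermediate
4 | (4R,4aS,8aR)-4-hydroxy-2,5,5,8a-tetramethyl-4a,5,8,8a-tetrahydronaphthalen-1(4H)-one (6α-hydroxy enone) | O[C@@H]1C=C(C)C(=O)[C@]2(C)CC=CC(C)(C)[C@H]12 | intermediate
5 | (2R,4R,4aS,8aR)-4-hydroxy-2,5,5,8a-tetramethyloctahydronaphthalen-1(2H)-one (6α-OH, 8β-CH3, C9 ketone) | O[C@@H]1C[C@@H](C)C(=O)[C@]2(C)CCCC(C)(C)[C@H]12 | intermediate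
6 | (R)-malic acid | OC(=O)C[C@@H](O)C(=O)O | starting material
7 | 2-[(2R,4R)-2-tert-butyl-5-oxo-1,3-dioxolan-4-yl]acetic acid | CC(C)(C)[C@@H]1O[C@H](CC(=O)O)C(=O)O1 | intermediate
8 | dilithium carboxylate ester-enolate of 7 | CC(C)(C)[C@@H]1OC(CC(=O)[O-])=C([O-])O1.[Li+].[Li+] | intermediate (not isolated)
9 | 2-[(2R,4S)-2-tert-butyl-4-(hydroxymethyl)-5-oxo-1,3-dioxolan-4-yl]acetic acid | CC(C)(C)[C@@H]1O[C@](CO)(CC(=O)O)C(=O)O1 | intermediate
10 | (2R,5S)-2-tert-butyl-5-(2-hydroxyethyl)-5-(hydroxymethyl)-1,3-dioxolan-4-one | CC(C)(C)[C@@H]1O[C@](CO)(CCO)C(=O)O1 | intermediate (not isolated)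
11 | (3S)-3-hydroxy-3-(hydroxymethyl)oxolan-2-one | OC[C@]1(CCOC1=O)O | intermediate
12 | (3S)-3-(triethylsilyloxy)-3-[(triethylsilyloxy)methyl]oxolan-2-one | CC[Si](CC)(CC)OC[C@]1(CCOC1=O)O[Si](CC)(CC)CC | intermediate
13 | (3S)-2-oxo-3-(triethylsilyloxy)oxolane-3-carbaldehyde | O=C[C@]1(CCOC1=O)O[Si](CC)(CC)CC | intermediate
14 | (3S)-3-ethynyl-3-(triethylsilyloxy)oxolan-2-one (C11–C16 fragment) | C#C[C@]1(CCOC1=O)O[Si](CC)(CC)CC | intermediate
15 | dichlorocerium acetylide of 14 (trivalent cerium) | Cl[Ce](Cl)C#C[C@]1(CCOC1=O)O[Si](CC)(CC)CC | intermediate (not isolated)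
16 | propargylic alcohol: cis-decalin with 6α-OH, 8β-CH3, 9α-OH and a 9β-ethynyl group ending at C13 of the (13S)-silyloxy lactone | O[C@@H]1C[C@@H](C)[C@@](O)(C#C[C@]3(CCOC3=O)O[Si](CC)(CC)CC)[C@]2(C)CCCC(C)(C)[C@H]12 | intermediate
17 | saturated diol: as 16 with C11–C12 as CH2CH2 (13R) | O[C@@H]1C[C@@H](C)[C@@](O)(CC[C@]3(CCOC3=O)O[Si](CC)(CC)CC)[C@]2(C)CCCC(C)(C)[C@H]12 | intermediate
18 | 6-oxo compound: C6 ketone, 9α-OH, 13-OSiEt3 | O=C1C[C@@H](C)[C@@](O)(CC[C@]3(CCOC3=O)O[Si](CC)(CC)CC)[C@]2(C)CCCC(C)(C)[C@H]12 | intermediate
19 | 6β-alcohol: equatorial 6β-OH, 9α-OH, 13-OSiEt3 | O[C@H]1C[C@@H](C)[C@@](O)(CC[C@]3(CCOC3=O)O[Si](CC)(CC)CC)[C@]2(C)CCCC(C)(C)[C@H]12 | intermediate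
20 | 6β-acetate: 6β-OAc, 9α-OH, 13-OSiEt3 | CC(=O)O[C@H]1C[C@@H](C)[C@@](O)(CC[C@]3(CCOC3=O)O[Si](CC)(CC)CC)[C@]2(C)CCCC(C)(C)[C@H]12 | intermediate
21 | CNP0081177.1, (5S,6S,8R,9R,10R,13R)-6-acetoxy-9,13-epoxylabdan-16,15-olide | CC(=O)O[C@H]1C[C@@H](C)[C@]2(CC[C@]3(CCOC3=O)O2)[C@]2(C)CCCC(C)(C)[C@H]12 | target

Total step count: 15 (9 on the decalin line, 6 for the C11–C16 fragment).
Longest linear sequence: 12 steps (6 → 21, steps 4–15); from quinone 1 the sequence is 9 steps (steps 1–3 and 10–15).

The three steps most likely to fail:

First, step 1. The cycloaddition may be slow because the cis-methyl group of the diene disfavours the s-cis conformer; ene reaction or acid-induced oligomerisation of the diene may take over, or enantiofacial control may be insufficient. The fallback sets out from 1 and 2: the cycloaddition is run with an achiral Lewis acid (BF3·OEt2 or SnCl4, CH2Cl2, −78 °C) or under high pressure, which gives 3 together with its mirror image, ent-adduct F1. The racemate is resolved by preparative chromatography on a chiral stationary phase, and the route is rejoined at 3.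

Second, step 10. Addition to the doubly α-branched ketone may be slow, so that enolisation at C8 (with loss of the kinetically set C8 configuration) or attack on the lactone competes. The fallback sets out from 4 and 14: the acetylide 15 is added to the C9 carbonyl of enone 4, which has no α-hydrogen and an sp2 neighbour, to give enyne diol F2. A single hydroxyl-directed hydrogenation ([Ir(cod)(PCy3)(py)]PF6, H2, CH2Cl2) then reduces the alkyne, C7=C8 from the α-face and C2=C3, and the route is rejoined at 17 (a C9 epimer would converge at 21).

Third, step 3. Delivery of hydrogen to the concave α-face of an electron-poor trisubstituted alkene may be slow, so that undirected β-face reduction and poor facial selectivity at C8 result. The fallback sets out from 3: DIBAL-H (CH2Cl2, −78 °C) reduces both carbonyls from the β-face to the 6α,9α-diol F3. Its electron-rich C7=C8 alkene, flanked by two α-hydroxyls, is hydrogenated under double direction ([Rh(nbd)(dppb)]BF4 or the iridium catalyst, H2) to saturated diol F4. Dess–Martin oxidation gives dione F5 with C8 intact, and NaBH4 at −78 °C reduces only the C6 carbonyl from the β-face, which rejoins the route at 5.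

Further compounds
F1 | step 1 | (4aR,8aS)-2,5,5,8a-tetramethyl-4a,5,8,8a-tetrahydronaphthalene-1,4-dione (enantiomer of 3) | O=C1C=C(C)C(=O)[C@@]2(C)CC=CC(C)(C)[C@@H]12
F2 | step 10 | enyne diol: 6α-OH, 9α-OH, 9β-ethynyl bonded to C13 of the silyloxy lactone, C7=C8 and C2=C3 retained | O[C@@H]1C=C(C)[C@@](O)(C#C[C@]3(CCOC3=O)O[Si](CC)(CC)CC)[C@]2(C)CC=CC(C)(C)[C@H]12
F3 | step 3 | (1S,4R,4aS,8aR)-2,5,5,8a-tetramethyl-1,4,4a,5,8,8a-hexahydronaphthalene-1,4-diol (6α,9α-diol) | O[C@@H]1C=C(C)[C@H](O)[C@]2(C)CC=CC(C)(C)[C@H]12
F4 | step 3 | (1S,2R,4R,4aS,8aR)-2,5,5,8a-tetramethyldecahydronaphthalene-1,4-diol (6α,9α-diol, 8β-CH3) | O[C@@H]1C[C@@H](C)[C@H](O)[C@]2(C)CCCC(C)(C)[C@H]12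
F5 | step 3 | (2R,4aS,8aR)-2,5,5,8a-tetramethyloctahydronaphthalene-1,4-dione (8β-CH3) | O=C1C[C@@H](C)C(=O)[C@]2(C)CCCC(C)(C)[C@H]12
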